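**Retrosynthetic overview**

1. Target 14 comes from 13 by hydrogenolysis of both benzyl ethers, 13 from 11 by O-methylation of the hydrogen-bonded C2 hydroxyl, and 11 from resorcinol ketone 9 by selective O-benzylation of the C4 hydroxyl.
2. Feature: in ring A (C1 acyl, C2 OMe, C3 bearing the CH2 to phenol ring C, C4 OH, C5–H, C6–H) the side-chain C=O and the oxygens on C2 and C4 sit on alternate carbons, so C1–C5 are a folded triketide chain whose doubly activated carbon C3 carries the benzylic CH2, and C6 is one extra carbon at formyl level.
3. Key disconnection of 9: C1–C6 and C5–C6, which opens ring A to the acyclic triketone 6 and Me2NCH(OMe)2 7 as the donor of C6.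
4. Triketone 6 comes from acylation of the dianion of 3 at a methyl group with ester 4, and 3 from C-benzylation of pentane-2,4-dione 1 with bromide 2; 1 is symmetric, so the chain is assembled without a regiochemical choice.
5. Ring order: the phenyl ring and ring C are bought; ring A is the only ring made, in step 3.

Key step: step 3

Remark: ring-A numbering is used throughout; octane carbons 5, 4, 3, 2 and 1 of triketone 6 become ring carbons C1, C2, C3, C4 and C5, and the acetal carbon of 7 becomes C6. The target has no stereocentre, the single centre of racemic 6 (C3) ends as an sp2 ring carbon, and bromide 2 is taken as a purchasable reagent.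

**Route**

Step 1
Reactants: 1 pentane-2,4-dione; 2 2-(benzyloxy)benzyl bromide
Product: 3 3-[2-(benzyloxy)benzyl]pentane-2,4-dione
Conditions: 1 (3 equiv), K2CO3 (1.5 equiv), acetone, reflux
Reagents that add atoms: 2-(benzyloxy)benzyl bromide 2, BrCc1ccccc1OCc1ccccc1
Why: SN2 C-alkylation of the potassium enolate of a 1,3-diketone at its central carbon by a reactive benzylic bromide; the excess of 1 should suppress double alkylation, and the soft benzylic electrophile favours carbon over oxygen.

Step 2
Reactants: 3 3-[2-(benzyloxy)benzyl]pentane-2,4-dione; 4 methyl 3-phenylpropanoate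
Product: 6 3-[2-(benzyloxy)benzyl]-8-phenyloctane-2,4,6-trione, via dilithio dianion 5 (not isolated)
Conditions: LiN(i-Pr)2 (2.1 equiv per 3), THF, −78 to 0 °C; then 4 (0.5 equiv per 3), 0 °C to rt; aq. HCl
Reagents that add atoms: methyl 3-phenylpropanoate 4, COC(=O)CCc1ccccc1
Why: Claisen-type acylation of a 1,3-diketone dianion, whose second deprotonation occurs at a methyl group so that the terminal carbanion attacks the ester; the two methyl groups of 3 are equivalent, so only one triketone can form, and the second equivalent of 5 serves to deprotonate the more acidic product (excess 3 is recoverable).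

Step 3
Reactants: 6 3-[2-(benzyloxy)benzyl]-8-phenyloctane-2,4,6-trione; 7 N,N-dimethylformamide dimethyl acetal
Product: 9 1-{3-[2-(benzyloxy)benzyl]-2,4-dihydroxyphenyl}-3-phenylpropan-1-one, via aminomethylene triketone 8 (not isolated)
Conditions: Me2NCH(OMe)2 (1.1 equiv), THF, rt, then remove volatiles; NaOMe (4 equiv), MeOH, 0 to 60 °C; aq. HCl
Reagents that add atoms: N,N-dimethylformamide dimethyl acetal 7, COC(OC)N(C)C
Why: Amide-acetal aminomethylenation should take place at rt at C1, the one CH2 of 6 that lies between two carbonyls (C3 is flanked in the same way but holds a single hydrogen and can only enolise, and the acetyl CH3 and the side-chain α-CH2 are singly activated), giving the push–pull enaminone 8 whose CH carbon is the future C6 and forming C1–C6. With NaOMe the extended enolate of the C2–C3–C4 diketone unit places nucleophilic character on the acetyl carbon C5, which adds to C6 and expels dimethylamine, a 6-endo-trig conjugate addition–elimination that closes ring A as a carbocycle and forms C5–C6; enolisation of the two ring ketones then gives the aromatic 2,4-dihydroxyphenyl ketone. The closest known reaction types are the aminomethylenation of 1,3-diketones with Me2NCH(OMe)2 and the base-induced aldol-type cyclisation and aromatisation of poly-β-carbonyl chains that carry an aldehyde-level carbon; the telescoped sequence applies them to a new chain. No stereocentre is created, and the racemic C3 centre of 6 becomes an sp2 ring carbon. The step needs carbon-over-oxygen selectivity in the closure: attack of the C4 enol oxygen on C6 would give a 3-acyl-4-pyranone, but methoxide can re-add at the unsubstituted ring carbon next to the ring oxygen and reopen it, so the oxygen path stays reversible while the carbon path is drained by aromatisation to the phenoxide; closure from C3 or from the side-chain α-carbon would need a four-membered ring.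

Step 4
Reactants: 9 1-{3-[2-(benzyloxy)benzyl]-2,4-dihydroxyphenyl}-3-phenylpropan-1-one; 10 benzyl bromide
Product: 11 1-{4-(benzyloxy)-3-[2-(benzyloxy)benzyl]-2-hydroxyphenyl}-3-phenylpropan-1-one
Conditions: BnBr (1.05 equiv), K2CO3 (1.2 equiv), acetone, reflux
Reagents that add atoms: benzyl bromide 10, BrCc1ccccc1
Why: Williamson etherification selective for the C4 hydroxyl, which is the more acidic one (para to the acyl group) and is not held in the hydrogen bond to the ketone that deactivates the C2 hydroxyl.

Step 5
Reactants: 11 1-{4-(benzyloxy)-3-[2-(benzyloxy)benzyl]-2-hydroxyphenyl}-3-phenylpropan-1-one; 12 iodomethane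
Product: 13 1-{4-(benzyloxy)-3-[2-(benzyloxy)benzyl]-2-methoxyphenyl}-3-phenylpropan-1-one
Conditions: MeI (5 equiv), K2CO3 (3 equiv), DMF, 50 °C
Reagents that add atoms: iodomethane 12, CI
Why: Williamson methylation of the remaining hydrogen-bonded phenol in a polar aprotic solvent with excess MeI; carbonate is too weak to enolise the ketone, so α-C-methylation should not compete.

Step 6
Reactants: 13 1-{4-(benzyloxy)-3-[2-(benzyloxy)benzyl]-2-methoxyphenyl}-3-phenylpropan-1-one
Product: 14 1-[4-hydroxy-3-(2-hydroxybenzyl)-2-methoxyphenyl]-3-phenylpropan-1-one
Conditions: H2 (1 atm), Pd/C (10 wt% Pd), EtOAc–MeOH, rt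
Reagents that add atoms: none
Why: Catalytic hydrogenolysis of both aryl benzyl ethers on palladium metal at 1 atm and rt, conditions under which the diarylmethane C–C bonds, the aryl methyl ether and the electron-rich aryl ketone should stay intact if the reaction is stopped after two equivalents of H2.

**Compound list**

1 | pentane-2,4-dione | CC(=O)CC(C)=O | starting material
2 | 2-(benzyloxy)benzyl bromide, i.e. 1-(benzyloxy)-2-(bromomethyl)benzene | BrCc1ccccc1OCc1ccccc1 | starting material
3 | 3-[2-(benzyloxy)benzyl]pentane-2,4-dione | CC(=O)C(Cc1ccccc1OCc1ccccc1)C(C)=O | intermediate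
4 | methyl 3-phenylpropanoate | COC(=O)CCc1ccccc1 | starting material
5 | dilithio dianion of 3 (dilithium dienolate, not isolated) | [Li+].[Li+].C=C([O-])C(Cc1ccccc1OCc1ccccc1)=C(C)[O-] | intermediate
6 | 3-[2-(benzyloxy)benzyl]-8-phenyloctane-2,4,6-trione (racemic, enolisable) | CC(=O)C(Cc1ccccc1OCc1ccccc1)C(=O)CC(=O)CCc1ccccc1 | intermediate
7 | N,N-dimethylformamide dimethyl acetal | COC(OC)N(C)C | starting material
8 | 3-[2-(benzyloxy)benzyl]-5-[(dimethylamino)methylidene]-8-phenyloctane-2,4,6-trione (not isolated) | CC(=O)C(Cc1ccccc1OCc1ccccc1)C(=O)C(=CN(C)C)C(=O)CCc1ccccc1 | intermediate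
9 | 1-{3-[2-(benzyloxy)benzyl]-2,4-dihydroxyphenyl}-3-phenylpropan-1-one | O=C(CCc1ccccc1)c1ccc(O)c(Cc2ccccc2OCc2ccccc2)c1O | intermediate
10 | benzyl bromide | BrCc1ccccc1 | starting material
11 | 1-{4-(benzyloxy)-3-[2-(benzyloxy)benzyl]-2-hydroxyphenyl}-3-phenylpropan-1-one | O=C(CCc1ccccc1)c1ccc(OCc2ccccc2)c(Cc2ccccc2OCc2ccccc2)c1O | intermediate
12 | iodomethane | CI | starting material
13 | 1-{4-(benzyloxy)-3-[2-(benzyloxy)benzyl]-2-methoxyphenyl}-3-phenylpropan-1-one | COc1c(C(=O)CCc2ccccc2)ccc(OCc2ccccc2)c1Cc1ccccc1OCc1ccccc1 | intermediate
14 | 1-[4-hydroxy-3-(2-hydroxybenzyl)-2-methoxyphenyl]-3-phenylpropan-1-one | COc1c(C(=O)CCc2ccccc2)ccc(O)c1Cc1ccccc1O | target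

**Step count and risks**

Total step count: 6. Longest linear sequence: 6 steps (from 1 and 2 to 14).

Steps most likely to fail:

1. Step 3. The closure may run through the enol oxygen instead of the methyl carbon and stall at the pyranone stage, or methoxide may cleave the acylated aminomethylene unit by retro-Claisen attack before the ring closes. Fallback, from 6 back to 9: the one-carbon unit would be placed at the other end of the chain. Triketone 6 would be converted into its trianion with excess LiN(i-Pr)2 in THF at 0 °C, where the third deprotonation is expected at the methyl group rather than the side-chain CH2. Formylation of that terminal carbon with ethyl formate would give 4-[2-(benzyloxy)benzyl]-3,5,7-trioxo-9-phenylnonanal F1, handled as its enol mixture. On buffering with aq. NaHCO3 the doubly activated C6 methylene of F1 (ring carbon C1) should attack the free aldehyde in a Knoevenagel-type aldol closure, and loss of water and enolisation would give 9. The same two ring bonds are made, but the nucleophile is now the most acidic carbon of the chain and no aminomethylene carbon is present for oxygen to attack.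

2. Step 2. Proton transfer from the α-CH2 of the ester to the dianion, together with quenching of the dianion by the acidic product, may leave low conversion and ester self-condensation. Fallback, from 3 back to 6: the dianion of 3 (LiN(i-Pr)2, THF, 0 °C) would be added to 3-phenylpropanal at −78 °C, an aldol addition that needs no excess dianion, giving 3-[2-(benzyloxy)benzyl]-6-hydroxy-8-phenyloctane-2,4-dione F2 as a diastereomer mixture. Oxidation of the β-hydroxy ketone with 2-iodoxybenzoic acid in EtOAc at reflux would give triketone 6.

3. Step 5. O-alkylation of the hydrogen-bonded phenoxide, flanked on both sides, may be slow, and forcing it may bring on C-methylation at the ketone α-carbon. Fallback, from 11 back to 13: the hydroxyl would be methylated without base by a Mitsunobu reaction (MeOH, PPh3, diisopropyl azodicarboxylate, THF, 0 °C to rt), which activates methanol instead of generating the phenoxide and so cannot form a ketone enolate; this fallback makes no new compound (F0).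

**Further compounds**

F1 | step 3 | 4-[2-(benzyloxy)benzyl]-3,5,7-trioxo-9-phenylnonanal | O=CCC(=O)C(Cc1ccccc1OCc1ccccc1)C(=O)CC(=O)CCc1ccccc1
F2 | step 2 | 3-[2-(benzyloxy)benzyl]-6-hydroxy-8-phenyloctane-2,4-dione (diastereomer mixture) | CC(=O)C(Cc1ccccc1OCc1ccccc1)C(=O)CC(O)CCc1ccccc1
F0 | step 5 | none | none
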